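**Retrosynthetic overview**
1. Target: 3-hexadecyl-2-hydroxy-5-methoxy-1,4-benzoquinone, ring numbered C1 (carbonyl), C2 (OH), C3 (hexadecyl), C4 (carbonyl), C5 (OMe), C6 (H). The C2 hydroxyl is unmasked last from a tert-butyl ether, and the quinone comes from oxidation of a 4-siloxyphenol.
2. Key disconnection: the C1–C6 bond, made by 6π electrocyclisation of a dienylketene (C1 = ketene carbon, C6 = terminal CH2 of a 1-methoxyvinyl group). The ketene is released by 4π ring-opening of a cyclobutenone.
3. Enabling feature: the para carbonyl carbons C1 and C4 are bridged on one side by the C2=C3 alkene (oxygen on C2, hexadecyl on C3), so C1–C2–C3–C4 maps onto a squarate-derived cyclobutenone with C4 as an oxygenated sp3 carbon. On the other side they are bridged by C5(OMe)=C6H, which is a 1-methoxyvinyl group on C4.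
4. Cyclobutenone: di-tert-butyl squarate plus 1-methoxyvinyllithium (C4–C5 bond) and O-silylation, then hexadecyllithium addition and 1,3-carbonyl transposition (C3–hexadecyl bond; the carbonyl ends next to the tert-butoxy carbon).
5. Ring order: the four-membered ring is bought with 1; the six-membered ring is closed in step 3 only.

Key step: step 3

Remark: the target is achiral. Compounds 5 and 10 are racemic, and 8 and 9 are diastereomer mixtures; all converge because their stereocentres become sp2 carbons.

Step 1
Reactants: 1 di-tert-butyl squarate (3,4-di-tert-butoxycyclobut-3-ene-1,2-dione); 2 methyl vinyl ether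
Product: 5 2,3-di-tert-butoxy-4-(tert-butyldimethylsilyloxy)-4-(1-methoxyvinyl)cyclobut-2-en-1-one (racemic), via 1-methoxyvinyllithium 3 (not isolated), via lithium alkoxide 4 (not isolated)
Conditions: 2, t-BuLi, THF, −78 → 0 °C; then 1, THF, −78 °C; then TBSOTf, −78 → 0 °C; aq. NaHCO3
Reagents that add atoms: tert-butyldimethylsilyl triflate (TBSOTf), CC(C)(C)[Si](C)(C)OS(=O)(=O)C(F)(F)F
Why: α-Lithiation of the enol ether gives acyl-anion equivalent 3, which should add 1,2 to one of the two equivalent carbonyls of the squarate ester (organolithium addition to a squaric ester), and the tertiary lithium alkoxide is trapped by the silyl triflate; the one new stereocentre forms racemic and is destroyed in step 3.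

Step 2
Reactants: 5 2,3-di-tert-butoxy-4-(tert-butyldimethylsilyloxy)-4-(1-methoxyvinyl)cyclobut-2-en-1-one; 6 1-iodohexadecane
Product: 10 2-tert-butoxy-4-(tert-butyldimethylsilyloxy)-3-hexadecyl-4-(1-methoxyvinyl)cyclobut-2-en-1-one (racemic), via hexadecyllithium 7 (not isolated), via lithium alkoxide 8 (not isolated), via trifluoroacetate ester 9 (not isolated)
Conditions: 6, t-BuLi (2 equiv), Et2O/pentane, −78 °C → rt (excess t-BuLi destroyed); then 5, THF, −78 °C; then 2,6-lutidine, TFAA, −78 → −20 °C; aq. NaHCO3
Reagents that add atoms: none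
Why: Lithium–iodine exchange gives 7, which should add 1,2 to the vinylogous-ester carbonyl of 5, and trifluoroacetylation of the new tertiary alkoxide triggers ionisation to an allyl cation stabilised by the distal tert-butoxy oxygen, which loses isobutene to leave the ketone at that carbon (organolithium addition followed by a Stork–Danheiser-type 1,3-carbonyl transposition, as practised on squarate adducts), so that hexadecyl sits on the β-carbon and the carbonyl next to the remaining tert-butoxy carbon; no new stereocentre survives.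

Step 3
Reactants: 10 2-tert-butoxy-4-(tert-butyldimethylsilyloxy)-3-hexadecyl-4-(1-methoxyvinyl)cyclobut-2-en-1-one
Product: 13 2-tert-butoxy-4-(tert-butyldimethylsilyloxy)-3-hexadecyl-5-methoxyphenol, via dienylketene 11 (not isolated), via cyclohexa-2,4-dienone 12 (not isolated)
Conditions: toluene (0.01 M, degassed), 110 °C
Reagents that add atoms: none
Why: Heating should open the cyclobutenone by conrotatory 4π electrocyclic cleavage of the bond between the carbonyl carbon and the siloxy-bearing sp3 carbon to give dienylketene 11, the siloxy donor rotating outward so that the 1-methoxyvinyl group turns inward, cis to the ketene. The ketene carbon (future C1) and the terminal CH2 of the enol ether (future C6) then bond in a thermal disrotatory 6π electrocyclisation, the mode by which the six-membered ring closes, giving cyclohexa-2,4-dienone 12, and enolisation of a C6 hydrogen aromatises it to phenol 13. The closest known reaction type is the Moore–Liebeskind thermal ring expansion of 4-alkenyl-4-hydroxy- or 4-siloxycyclobutenones to hydroquinone derivatives. No stereocentre is created, and the racemic sp3 centre of 10 becomes sp2. The step needs outward torquoselectivity of the oxygen substituent, secured by the donor siloxy group on the sp3 carbon, and a fixed placement of substituents, secured because the ketene carbon is already bonded to the tert-butoxy carbon and the vinyl group to the siloxy carbon; high dilution in a non-nucleophilic solvent keeps the ketene from intermolecular capture. In this one operation the six-membered ring should appear with all six substituents in their final positions and both future quinone oxygens in place.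

Step 4
Reactants: 13 2-tert-butoxy-4-(tert-butyldimethylsilyloxy)-3-hexadecyl-5-methoxyphenol
Product: 14 2-tert-butoxy-3-hexadecyl-5-methoxy-1,4-benzoquinone
Conditions: PhI(OAc)2, MeCN/H2O, 0 °C
Reagents that add atoms: none
Why: Oxidative dearomatisation of a para-oxygenated phenol by the trivalent iodine reagent should give an O-silyl oxocarbenium ion that water desilylates to the para-quinone, under weakly acidic conditions that spare the tert-butyl and methyl vinylogous esters.

Step 5
Reactants: 14 2-tert-butoxy-3-hexadecyl-5-methoxy-1,4-benzoquinone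
Product: 15 3-hexadecyl-2-hydroxy-5-methoxy-1,4-benzoquinone (target)
Conditions: TFA, CH2Cl2, 0 °C → rt
Reagents that add atoms: none
Why: Acidolysis of the tert-butyl vinylogous ester (tert-butyl ether cleavage by loss of isobutene) should free the C2 hydroxyl, while the C5 methyl ether cannot ionise and stays.

**Compound list**
1 | di-tert-butyl squarate (3,4-di-tert-butoxycyclobut-3-ene-1,2-dione) | CC(C)(C)OC1=C(OC(C)(C)C)C(=O)C1=O | starting material
2 | methyl vinyl ether | COC=C | starting material
3 | 1-methoxyvinyllithium | [Li]C(=C)OC | intermediate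
4 | lithium 2,3-di-tert-butoxy-1-(1-methoxyvinyl)-4-oxocyclobut-2-en-1-olate (racemic) | [Li]OC1(C(=C)OC)C(OC(C)(C)C)=C(OC(C)(C)C)C1=O | intermediate
5 | 2,3-di-tert-butoxy-4-(tert-butyldimethylsilyloxy)-4-(1-methoxyvinyl)cyclobut-2-en-1-one (racemic) | COC(=C)C1(O[Si](C)(C)C(C)(C)C)C(OC(C)(C)C)=C(OC(C)(C)C)C1=O | intermediate
6 | 1-iodohexadecane | CCCCCCCCCCCCCCCCI | starting material
7 | hexadecyllithium | [Li]CCCCCCCCCCCCCCCC | intermediate
8 | lithium 2,3-di-tert-butoxy-4-(tert-butyldimethylsilyloxy)-1-hexadecyl-4-(1-methoxyvinyl)cyclobut-2-en-1-olate (racemic, diastereomer mixture) | CCCCCCCCCCCCCCCCC1(O[Li])C(OC(C)(C)C)=C(OC(C)(C)C)C1(O[Si](C)(C)C(C)(C)C)C(=C)OC | intermediate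
9 | 2,3-di-tert-butoxy-4-(tert-butyldimethylsilyloxy)-1-hexadecyl-4-(1-methoxyvinyl)cyclobut-2-en-1-yl trifluoroacetate (racemic, diastereomer mixture) | CCCCCCCCCCCCCCCCC1(OC(=O)C(F)(F)F)C(OC(C)(C)C)=C(OC(C)(C)C)C1(O[Si](C)(C)C(C)(C)C)C(=C)OC | intermediate
10 | 2-tert-butoxy-4-(tert-butyldimethylsilyloxy)-3-hexadecyl-4-(1-methoxyvinyl)cyclobut-2-en-1-one (racemic) | CCCCCCCCCCCCCCCCC1=C(OC(C)(C)C)C(=O)C1(O[Si](C)(C)C(C)(C)C)C(=C)OC | intermediate
11 | (E)-2-tert-butoxy-4-(tert-butyldimethylsilyloxy)-3-hexadecyl-5-methoxyhexa-1,3,5-trien-1-one (dienylketene; vinyl group cis to the ketene carbon) | O=C=C(OC(C)(C)C)/C(CCCCCCCCCCCCCCCC)=C(/O[Si](C)(C)C(C)(C)C)C(=C)OC | intermediate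
12 | 2-tert-butoxy-4-(tert-butyldimethylsilyloxy)-3-hexadecyl-5-methoxycyclohexa-2,4-dien-1-one | O=C1CC(OC)=C(O[Si](C)(C)C(C)(C)C)C(CCCCCCCCCCCCCCCC)=C1OC(C)(C)C | intermediate
13 | 2-tert-butoxy-4-(tert-butyldimethylsilyloxy)-3-hexadecyl-5-methoxyphenol | Oc1cc(OC)c(O[Si](C)(C)C(C)(C)C)c(CCCCCCCCCCCCCCCC)c1OC(C)(C)C | intermediate
14 | 2-tert-butoxy-3-hexadecyl-5-methoxy-1,4-benzoquinone | CCCCCCCCCCCCCCCCC1=C(OC(C)(C)C)C(=O)C=C(OC)C1=O | intermediate
15 | 3-hexadecyl-2-hydroxy-5-methoxy-1,4-benzoquinone | CCCCCCCCCCCCCCCCC1=C(O)C(=O)C=C(OC)C1=O | target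

**Step count and risks**
Total step count: 5. Longest linear sequence: 5 steps (1 → 5 → 10 → 13 → 14 → 15).

Steps most likely to fail:

1. Step 2. The silyl group may migrate between the two vicinal oxygens of alkoxide 8, or ionisation may occur at the wrong carbinol carbon, which would move the carbonyl to the wrong ring carbon; the trifluoroacetic acid set free may also protonate the enol ether. The fallback replaces the silyl ether by a methyl ether that cannot migrate and is removed oxidatively; it sets out from 4 (made from 1 and 3 as in step 1) and comes back at 14. Alkoxide 4 is quenched with aq. NH4Cl to give 2,3-di-tert-butoxy-4-hydroxy-4-(1-methoxyvinyl)cyclobut-2-en-1-one F1, which is O-methylated (MeI, Ag2O, K2CO3, MeCN) to 2,3-di-tert-butoxy-4-methoxy-4-(1-methoxyvinyl)cyclobut-2-en-1-one F2. Addition of 7 at −78 °C gives the lithium alkoxide F3, TFAA converts it to the trifluoroacetate ester F4, and ionisation with loss of isobutene should give 2-tert-butoxy-3-hexadecyl-4-methoxy-4-(1-methoxyvinyl)cyclobut-2-en-1-one F5. Thermolysis in toluene at 110 °C, through the dienylketene F6 and the cyclohexa-2,4-dienone F7, should give 2-tert-butoxy-3-hexadecyl-4,5-dimethoxyphenol F8. Oxidative demethylation of this para-methoxyphenol with (NH4)2Ce(NO3)6 in MeCN/H2O at 0 °C should then give 14.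

2. Step 3. The dienylketene may be diverted before the 6π closure, by inward rotation of the siloxy group, by intermolecular capture or oligomerisation through the electron-rich enol ether, or by thermal loss of isobutene. The fallback abandons ring construction and functionalises an intact arene; it sets out from 6 and comes back at 15. Purchased 1,2,4,5-tetramethoxybenzene F9 is lithiated between two methoxy groups (n-BuLi, TMEDA, THF, 0 °C) to 2,3,5,6-tetramethoxyphenyllithium F10, which is alkylated with 6 to 3-hexadecyl-1,2,4,5-tetramethoxybenzene F11. Oxidative demethylation with (NH4)2Ce(NO3)6 in MeCN/H2O should give 3-hexadecyl-2,5-dimethoxy-1,4-benzoquinone F12. Partial hydrolysis with 70% HClO4 in dioxane at rt should cleave the C2 methoxy group, which is twisted out of conjugation by the flanking hexadecyl chain and is expected to be the more labile vinylogous ester, to give 15.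

3. Step 4. The oxidised phenol may be captured by a nucleophile at C6, over-oxidised, or lose its tert-butyl group during the oxidative desilylation. The fallback separates desilylation from oxidation; it sets out from 13 and comes back at 14. Bu4NF in THF at 0 °C under argon should give 2-tert-butoxy-3-hexadecyl-5-methoxybenzene-1,4-diol F13, which Ag2O in Et2O at rt should dehydrogenate to 14.

**Further compounds**
F1 | step 2 | 2,3-di-tert-butoxy-4-hydroxy-4-(1-methoxyvinyl)cyclobut-2-en-1-one (racemic) | COC(=C)C1(O)C(OC(C)(C)C)=C(OC(C)(C)C)C1=O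
F2 | step 2 | 2,3-di-tert-butoxy-4-methoxy-4-(1-methoxyvinyl)cyclobut-2-en-1-one (racemic) | COC(=C)C1(OC)C(OC(C)(C)C)=C(OC(C)(C)C)C1=O
F3 | step 2 | lithium 2,3-di-tert-butoxy-1-hexadecyl-4-methoxy-4-(1-methoxyvinyl)cyclobut-2-en-1-olate (diastereomer mixture) | CCCCCCCCCCCCCCCCC1(O[Li])C(OC(C)(C)C)=C(OC(C)(C)C)C1(OC)C(=C)OC
F4 | step 2 | 2,3-di-tert-butoxy-1-hexadecyl-4-methoxy-4-(1-methoxyvinyl)cyclobut-2-en-1-yl trifluoroacetate (diastereomer mixture) | CCCCCCCCCCCCCCCCC1(OC(=O)C(F)(F)F)C(OC(C)(C)C)=C(OC(C)(C)C)C1(OC)C(=C)OC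
F5 | step 2 | 2-tert-butoxy-3-hexadecyl-4-methoxy-4-(1-methoxyvinyl)cyclobut-2-en-1-one (racemic) | CCCCCCCCCCCCCCCCC1=C(OC(C)(C)C)C(=O)C1(OC)C(=C)OC
F6 | step 2 | (E)-2-tert-butoxy-3-hexadecyl-4,5-dimethoxyhexa-1,3,5-trien-1-one (dienylketene) | O=C=C(OC(C)(C)C)/C(CCCCCCCCCCCCCCCC)=C(/OC)C(=C)OC
F7 | step 2 | 2-tert-butoxy-3-hexadecyl-4,5-dimethoxycyclohexa-2,4-dien-1-one | O=C1CC(OC)=C(OC)C(CCCCCCCCCCCCCCCC)=C1OC(C)(C)C
F8 | step 2 | 2-tert-butoxy-3-hexadecyl-4,5-dimethoxyphenol | Oc1cc(OC)c(OC)c(CCCCCCCCCCCCCCCC)c1OC(C)(C)C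
F9 | step 3 | 1,2,4,5-tetramethoxybenzene (purchased) | COc1cc(OC)c(OC)cc1OC
F10 | step 3 | 2,3,5,6-tetramethoxyphenyllithium | [Li]c1c(OC)c(OC)cc(OC)c1OC
F11 | step 3 | 3-hexadecyl-1,2,4,5-tetramethoxybenzene | CCCCCCCCCCCCCCCCc1c(OC)c(OC)cc(OC)c1OC
F12 | step 3 | 3-hexadecyl-2,5-dimethoxy-1,4-benzoquinone | CCCCCCCCCCCCCCCCC1=C(OC)C(=O)C=C(OC)C1=O
F13 | step 4 | 2-tert-butoxy-3-hexadecyl-5-methoxybenzene-1,4-diol | Oc1cc(OC)c(O)c(CCCCCCCCCCCCCCCC)c1OC(C)(C)C
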